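The numbers in the tables stem from a simulated flask on assumed constants, noise included.

At early times the ochre run moves fast: by 2.00 h it holds 10.9% of left-handed and 6.2% of right-handed product, yet by 40.0 h it has stopped well short of the charge.

the same everywhere: left-handed substrate 0.19 M; right-handed substrate 0.19 M; coupling partner 0.475 M; racemization catalyst 0.38 mM

|  | free catalyst | remark | time |
|---|---|---|---|
| ochre | 2.6 mM | run made earlier |  |
| flask | 5.3 mM |  | 8.0 d |

ochre run (percent of the left-handed substrate and right-handed substrate together charged)

| time / h | left-handed product / % | right-handed product / % |
|---|---|---|
| 2.00 | 10.9 | 6.2 |
| 6.00 | 21.1 | 10.5 |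
| 10.0 | 27.7 | 13.6 |
| 15.0 | 30.4 | 15.3 |
| 25.0 | 34.9 | 16.8 |
| 30.0 | 36.2 | 17.2 |
| 40.0 | 34.6 | 18.9 |

(each reading ± 1 percentage point)

- free catalyst is single-handed; left-handed substrate and right-handed substrate are mirror images of each other, charged as a racemate, each of them at the stated concentration
- what was read earlier has a scatter of 1 percentage point, one standard deviation
- an excess is the difference of the two amounts in percent of their sum
- an excess is below zero if the other one leads
- no earlier run changes the charge of free catalyst; that part of a forecast is a guess

- left-handed product and right-handed product together, in percent of the left-handed substrate and right-handed substrate charged together, at 8.0 d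
- excess of left-handed product over right-handed product in the product at 8.0 d
- whether the exchange between left-handed substrate and right-handed substrate keeps pace with the reaction: how far the product's excess at 8.0 d gets from its value without exchange to its value with instant exchange (above 80% keeps pace, below 20% hardly takes part, else lags behind)

Read this table through the fraction of substrate left, not the fraction made, and call minus the natural logarithm of that fraction the reach. As a working assumption of mine, treat both substrates as one pool and that pool as pseudo-first-order, so that the reach climbs at a rate proportional to [free catalyst] times [coupling partner].

Row by row, the ochre reach is 0.188 at 2.00 h, 0.533 at 10.0 h and 0.764 at 30.0 h. The last ochre row leaves 46.5%, a reach of 0.766, and this reading of the plateau, the final reach that a charge of catalyst buys, is what I carry. The first 2.00 h of the ochre run gained more than the stretch from 30.0 h to 40.0 h. Coupling has used 0.203 M of the 0.475 M of partner, so I read the stop as the catalyst dying.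

If the death is first-order, I scale the reach with the catalyst charge, which is a guess, and with the partner at the halfway point, 0.373 M in the ochre run. The flask has twice the catalyst, so I first put its reach at 1.56, a yield of 79.0%. That puts its halfway partner at 0.325 M, which trims the reach to 1.36 and the yield to 74.3%.

From 6.00 h to 30.0 h the ochre product grows while its excess holds, pooled at 34.4%. So I expect that excess in the flask, with exchange keeping pace.

The forecast, holding that “the catalyst appears to die”, gives 75%, a little above my yield, and an excess of 32%, below mine, and its verdict on the exchange is: keeps pace.

The flask gives 73.2% with an excess of 31.5%, and its exchange keeps pace, getting 89% of the way against the 80% required.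

    2 coupling partner → self-condensation product (k = 9.10 × 10⁻⁶ M⁻¹ s⁻¹)
    coupling partner + free catalyst + right-handed substrate → free catalyst + right-handed product (k = 0.0150 M⁻² s⁻¹)
    coupling partner + free catalyst + left-handed substrate → free catalyst + left-handed product (k = 0.0300 M⁻² s⁻¹)
    left-handed substrate + racemization catalyst ⇌ right-handed substrate + racemization catalyst, rate k4*[racemization catalyst]*[left-handed substrate] forward; the back reaction follows from the equilibrium constant (k = 0.520 M⁻¹ s⁻¹)
    free catalyst → spent catalyst (k = 2.00 × 10⁻⁵ s⁻¹)

The flask's reach comes to 1.32, close to my 1.36. Now take the neighbouring flask with 0.0013 M of free catalyst, half the ochre charge. Scaling by catalyst, I first put its reach at 0.383, a yield of 31.8%, and its halfway partner of 0.415 M lifts the reach to 0.425, a yield of 34.6%. That neighbouring flask gives 35.6%.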